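**Remark (assumption).** The target has no stereocentre and no hindered axis (the diaryl ether rotates freely), so it is achiral. "Single enantiomer" is taken to mean the one constitution shown: 4,6-dibromo-2-(3,5-dibromo-2-methoxyphenoxy)-3-methoxyphenol.

**Retrosynthetic overview**
- 11 ⇒ enone 8 by cutting C4–Br, C6–Br and the aromatic sextet of ring B. Ring B (C1 OH, C2 OAr, C3 OMe, C4/C6 Br) is read as a cyclohexane-1,3-dione: oxygens on the two carbonyl carbons, bromines on their α-carbons, the ether on the carbon between them. One Br2 operation aromatises and dibrominates.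
- 8 ⇒ enol 7 by O-methylation of a symmetric dione, so C1 (future OH) and C3 (future OMe) are told apart before the ring is aromatic.
- 7 ⇒ phenol 4 + diazo-dione 6 by cutting the C2(ring B)–O bond: Rh-carbenoid O–H insertion makes the di-ortho-oxygenated ether bond at a non-aromatic carbon, with no aryl–X coupling.
- 4 ⇐ 3,5-dibromosalicylaldehyde 1 (O-methylation, Baeyer–Villiger), so ring A is bought with both bromines in place; 6 ⇐ cyclohexane-1,3-dione 5.
- Ring order: ring A is preformed; the ring B carbocycle is bought as 5 and aromatised in the last step; no ring closure is needed.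

Key step: step 6

**Route**

Step 1
Reactants: 1 3,5-dibromo-2-hydroxybenzaldehyde
Product: 2 3,5-dibromo-2-methoxybenzaldehyde
Conditions: MeI, K2CO3, DMF, rt
Reagents that add atoms: iodomethane, CI
Why: Williamson O-methylation (SN2) of the acidic, H-bonded phenol should proceed cleanly in K2CO3/DMF, with the aldehyde and both C–Br bonds inert.

Step 2
Reactants: 2 3,5-dibromo-2-methoxybenzaldehyde
Product: 4 3,5-dibromo-2-methoxyphenol, via aryl formate 3 (not isolated)
Conditions: mCPBA, CH2Cl2, rt → 40 °C; then MeOH, Et3N (cat.), rt
Reagents that add atoms: 3-chloroperoxybenzoic acid, OOC(=O)c1cccc(Cl)c1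
Why: Baeyer–Villiger (Dakin-type) oxidation, in which the ortho-methoxy donor should favour aryl over hydride migration in the Criegee adduct to give formate 3, which mild methanolysis should cleave to the phenol without touching C–Br or OMe.

Step 3
Reactants: 5 cyclohexane-1,3-dione
Product: 6 2-diazocyclohexane-1,3-dione
Conditions: p-ABSA, Et3N, MeCN, 0 °C → rt
Reagents that add atoms: 4-acetamidobenzenesulfonyl azide, CC(=O)Nc1ccc(cc1)S(=O)(=O)N=[N+]=[N-]
Why: Regitz diazo transfer to the acidic C2 methylene of a 1,3-dione is a standard, high-fidelity reaction.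

Step 4
Reactants: 4 3,5-dibromo-2-methoxyphenol (1.5 equiv); 6 2-diazocyclohexane-1,3-dione
Product: 7 2-(3,5-dibromo-2-methoxyphenoxy)-3-hydroxycyclohex-2-en-1-one
Conditions: Rh2(OAc)4 (1 mol%), PhCF3, 80 °C, slow addition of 6; excess 4 recovered by NaHCO3 extraction of the more acidic 7
Reagents that add atoms: none
Why: Rh(II)-carbenoid O–H insertion (oxonium ylide, then 1,2-proton shift) of an electrophilic acceptor/acceptor carbenoid into the phenol should form the ring B C2–O bond and leave the dione as enol 7; the dibromo-deactivated arene should not compete by C–H insertion, and excess phenol with slow diazo addition should suppress a second insertion into the enol O–H of 7.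

Step 5
Reactants: 7 2-(3,5-dibromo-2-methoxyphenoxy)-3-hydroxycyclohex-2-en-1-one
Product: 8 2-(3,5-dibromo-2-methoxyphenoxy)-3-methoxycyclohex-2-en-1-one
Conditions: TMSCHN2, MeOH–toluene (1:4), 0 °C → rt
Reagents that add atoms: (trimethylsilyl)diazomethane, C[Si](C)(C)C=[N+]=[N-]
Why: O-methylation of a vinylogous acid by a diazoalkane (proton transfer, then SN2 at the methyldiazonium carbon by the enolate oxygen) should give a single vinylogous ester, because the two oxygens of the symmetric dione are equivalent, and no free phenol is present to compete.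

Step 6
Reactants: 8 2-(3,5-dibromo-2-methoxyphenoxy)-3-methoxycyclohex-2-en-1-one
Product: 11 4,6-dibromo-2-(3,5-dibromo-2-methoxyphenoxy)-3-methoxyphenol, via γ-bromo enone 9 (not isolated), via phenol 10 (not isolated)
Conditions: Br2 (3.05 equiv), AcOH, 15 → 50 °C
Reagents that add atoms: bromine, BrBr
Why: Acid-catalysed enolisation of 8 to the linear dienol and γ-bromination should give 9, which should lose HBr by ionisation to an arenium-type cation and deprotonation at C5 (driven by aromatisation) and tautomerise to phenol 10; this phenol is far more nucleophilic than 8 and should take the remaining two equivalents of bromine by electrophilic aromatic substitution. The closest known reaction type is the Br2/AcOH halogenative aromatisation of 2-substituted cyclohexane-1,3-diones to 4,6-dibromoresorcinols, applied here to the mono-enol ether. No ring is closed (ring B is aromatised), and the only stereocentre on the pathway (C4 of racemic 9) is destroyed, so the product is achiral. The regioselectivity of the two substitutions is secured by the substrate: C4 and C6 are each ortho/para to both C1–OH and C3–OMe, whereas C5 is meta to all three oxygens. Ring A should be spared because it carries two bromines, its methoxy-activated positions are already occupied and its free positions are meta to OMe, and the stoichiometry of 3.05 equiv leaves no excess bromine. The C1–OH/C3–OMe distinction set in step 5 should persist, since the enol ether becomes a robust aryl methyl ether once the ring aromatises.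

**Compound list**
1 | 3,5-dibromo-2-hydroxybenzaldehyde | O=Cc1cc(Br)cc(Br)c1O | starting material
2 | 3,5-dibromo-2-methoxybenzaldehyde | COc1c(Br)cc(Br)cc1C=O | intermediate
3 | 3,5-dibromo-2-methoxyphenyl formate | COc1c(Br)cc(Br)cc1OC=O | intermediate (not isolated)
4 | 3,5-dibromo-2-methoxyphenol | COc1c(Br)cc(Br)cc1O | intermediate
5 | cyclohexane-1,3-dione | O=C1CCCC(=O)C1 | starting material
6 | 2-diazocyclohexane-1,3-dione | [N-]=[N+]=C1C(=O)CCCC1=O | intermediate
7 | 2-(3,5-dibromo-2-methoxyphenoxy)-3-hydroxycyclohex-2-en-1-one | COc1c(Br)cc(Br)cc1OC1=C(O)CCCC1=O | intermediate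
8 | 2-(3,5-dibromo-2-methoxyphenoxy)-3-methoxycyclohex-2-en-1-one | COc1c(Br)cc(Br)cc1OC1=C(OC)CCCC1=O | intermediate
9 | 4-bromo-2-(3,5-dibromo-2-methoxyphenoxy)-3-methoxycyclohex-2-en-1-one (racemic) | COc1c(Br)cc(Br)cc1OC1=C(OC)C(Br)CCC1=O | intermediate (not isolated)
10 | 2-(3,5-dibromo-2-methoxyphenoxy)-3-methoxyphenol | COc1c(Br)cc(Br)cc1Oc1c(O)cccc1OC | intermediate (not isolated)
11 | 4,6-dibromo-2-(3,5-dibromo-2-methoxyphenoxy)-3-methoxyphenol | COc1c(Br)cc(Br)cc1Oc1c(O)c(Br)cc(Br)c1OC | target

**Step count**
Total steps: 6. Longest linear sequence: 5 (steps 1, 2, 4, 5, 6).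

**Steps most likely to fail**

1. Step 6 (key step). The enol methyl group may be lost to HBr before the ring aromatises, or dehydrobromination may stall so that bromine is spread over non-aromatic bromo-ketones instead of being funnelled to the arene. Fallback (sets out from 8, returns at 10 and from there to 11): dehydrogenation is separated from halogenation. Kinetic deprotonation of 8 at C6 (LDA, THF, −78 °C) and trapping with PhSeCl should give 2-(3,5-dibromo-2-methoxyphenoxy)-3-methoxy-6-(phenylselanyl)cyclohex-2-en-1-one F1. Oxidation (H2O2, pyridine, CH2Cl2, 0 °C → rt) should give 2-(3,5-dibromo-2-methoxyphenoxy)-3-methoxy-6-(phenylseleninyl)cyclohex-2-en-1-one F2, not isolated, whose syn-elimination and tautomerisation should deliver phenol 10, now isolated. NBS (2.05 equiv, MeCN, 0 °C) should then brominate C4 and C6 to give 11.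

2. Step 4. The carbenoid may be diverted (Wolff ring contraction, attack at the ortho-methoxy oxygen, or a second insertion into the enol O–H of the product), and capture by the hindered, weakly nucleophilic phenol may be slow. Fallback (sets out from 4, returns at 10 and from there to 11): the conventional aryl-ether logic, which makes steps 3, 5 and 6 unnecessary. SNAr of 4 on 2-fluoro-3-methoxybenzaldehyde F3 (K2CO3, DMF, 110 °C; fluoride activated by the ortho-formyl group) should give 2-(3,5-dibromo-2-methoxyphenoxy)-3-methoxybenzaldehyde F4. Baeyer–Villiger oxidation (mCPBA, CH2Cl2) to 2-(3,5-dibromo-2-methoxyphenoxy)-3-methoxyphenyl formate F5 and methanolysis (MeOH, Et3N cat.) should give phenol 10. NBS (2.05 equiv, MeCN, 0 °C) should then give 11.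

3. Step 5. The vinylogous ester may hydrolyse back to 7 during isolation, or methylation may be incomplete, so that the material entering step 6 is not uniformly differentiated at C1/C3. Fallback (sets out from 7, returns at 11): aromatise first and methylate last. Treating 7 with Br2 (3.05 equiv, AcOH, 15 → 50 °C) should give 4,6-dibromo-2-(3,5-dibromo-2-methoxyphenoxy)benzene-1,3-diol F6, the parent case of the halogenative aromatisation. Its two hydroxyls are equivalent by symmetry, so mono-O-methylation (MeI 1.0 equiv, K2CO3 1.0 equiv, acetone, rt) can give only 11 as the mono-ether. Over-methylation is limited by the stoichiometry, and unreacted F6 is recycled.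

**Further compounds**
F1 | step 6 | 2-(3,5-dibromo-2-methoxyphenoxy)-3-methoxy-6-(phenylselanyl)cyclohex-2-en-1-one (racemic) | COc1c(Br)cc(Br)cc1OC1=C(OC)CCC([Se]c2ccccc2)C1=O
F2 | step 6 | 2-(3,5-dibromo-2-methoxyphenoxy)-3-methoxy-6-(phenylseleninyl)cyclohex-2-en-1-one (not isolated) | COc1c(Br)cc(Br)cc1OC1=C(OC)CCC([Se](=O)c2ccccc2)C1=O
F3 | step 4 | 2-fluoro-3-methoxybenzaldehyde | COc1cccc(C=O)c1F
F4 | step 4 | 2-(3,5-dibromo-2-methoxyphenoxy)-3-methoxybenzaldehyde | COc1c(Br)cc(Br)cc1Oc1c(C=O)cccc1OC
F5 | step 4 | 2-(3,5-dibromo-2-methoxyphenoxy)-3-methoxyphenyl formate | COc1c(Br)cc(Br)cc1Oc1c(OC=O)cccc1OC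
F6 | step 5 | 4,6-dibromo-2-(3,5-dibromo-2-methoxyphenoxy)benzene-1,3-diol | COc1c(Br)cc(Br)cc1Oc1c(O)c(Br)cc(Br)c1O
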